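**Retrosynthetic overview**
1. Rings C and F are both 2-aryl-3-hydroxychromans. Cutting their benzylic ether bonds O1–C2 (2,3-trans ring C) and O1'–C2' (2,3-cis ring F) leads back to bis-epoxide 20, in which the ring A phenol faces a (2S,3S)-trans-epoxide and the ring D phenol a (2'R,3'S)-cis-epoxide; both rings close in one operation with inversion at C2 and C2'.
2. Both epoxides come from diene 17: Shi epoxidation of the E-olefin C2=C3 and Jacobsen–Katsuki epoxidation of the Z-olefin C2'=C3'. The two phenols travel as triisopropylsilyl ethers.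
3. The C4 methine (bonded to ring A and to C6' of ring D) is set by rhodium/BINAP conjugate addition of ring D boronate 13 to the ring A/ring B chalcone 4; the ketone becomes the E-olefin by enol triflate reduction.
4. Boronate 13 comes from bromosalicylaldehyde 8 and arylacetylene 6 (addition, deoxygenation, semihydrogenation, borylation). Rings A and D both derive from aldehyde 1, so no symmetric dialdehyde has to be desymmetrised.
5. Ring order: rings A, B, D and E are bought as benzyl-protected arenes; rings C and F are formed last, together, and hydrogenolysis ends the route.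

Key step: step 16

Remark 1: the SMILES is read as (2R,3S,4S) in the upper unit (rings A, C, B; 2,3-trans, 3,4-cis) and (2S,3S) in the lower unit (rings D, F, E, primed locants; 2,3-cis), joined C4–C6'.
Remark 2: the senses of induction in steps 10, 13 and 14 are assigned from the empirical models of the parent catalysts and are to be checked on the first product; the antipodal ligand or catalyst is available in each case.

**Step 1**
Reactants: 1 4-(benzyloxy)-2-hydroxybenzaldehyde; 2 1-[4-(benzyloxy)phenyl]ethan-1-one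
Product: 3 (E)-3-[4-(benzyloxy)-2-hydroxyphenyl]-1-[4-(benzyloxy)phenyl]prop-2-en-1-one
Conditions: KOH (50% aq.), EtOH, 0 °C → rt; AcOH to pH 6
Reagents that add atoms: none
Why: Claisen–Schmidt condensation: the methyl ketone enolate adds to the aldehyde and the aldol loses water to the conjugated E-enone, the ortho-phenoxide slowing but not preventing the addition; no stereocentre is formed.

**Step 2**
Reactants: 3 (E)-3-[4-(benzyloxy)-2-hydroxyphenyl]-1-[4-(benzyloxy)phenyl]prop-2-en-1-one
Product: 4 (E)-3-{4-(benzyloxy)-2-[(triisopropylsilyl)oxy]phenyl}-1-[4-(benzyloxy)phenyl]prop-2-en-1-one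
Conditions: TIPSOTf, 2,6-lutidine, CH2Cl2, 0 °C
Reagents that add atoms: triisopropylsilyl trifluoromethanesulfonate, CC(C)[Si](OS(=O)(=O)C(F)(F)F)(C(C)C)C(C)C
Why: O-silylation of the phenol; the triisopropylsilyl ether should survive the aqueous base of steps 10, 13 and 14, leave with fluoride next to epoxides, and keep the later ketone from cyclising onto this oxygen.

**Step 3**
Reactants: 5 3,4-bis(benzyloxy)benzaldehyde
Product: 6 1,2-bis(benzyloxy)-4-ethynylbenzene
Conditions: dimethyl (1-diazo-2-oxopropyl)phosphonate, K2CO3, MeOH, rt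
Reagents that add atoms: dimethyl (1-diazo-2-oxopropyl)phosphonate, CC(=O)C(=[N+]=[N-])P(=O)(OC)OC
Why: Ohira–Bestmann form of the Seyferth–Gilbert homologation: methanolysis frees the diazomethylphosphonate anion, which olefinates the aldehyde and loses N2 to give the terminal alkyne under conditions inert to benzyl ethers.

**Step 4**
Reactants: 1 4-(benzyloxy)-2-hydroxybenzaldehyde
Product: 7 4-(benzyloxy)-5-bromo-2-hydroxybenzaldehyde
Conditions: NBS, MeCN, 0 °C → rt, dark
Reagents that add atoms: N-bromosuccinimide, BrN1C(=O)CCC1=O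
Why: Electrophilic aromatic bromination: C5 is para to the hydroxyl, ortho to the benzyloxy group and meta to the formyl group, whereas C3 lies between two oxygens, so bromine should enter at the future C6'.

**Step 5**
Reactants: 7 4-(benzyloxy)-5-bromo-2-hydroxybenzaldehyde
Product: 8 4-(benzyloxy)-5-bromo-2-[(triisopropylsilyl)oxy]benzaldehyde
Conditions: TIPSOTf, 2,6-lutidine, CH2Cl2, 0 °C
Reagents that add atoms: triisopropylsilyl trifluoromethanesulfonate, CC(C)[Si](OS(=O)(=O)C(F)(F)F)(C(C)C)C(C)C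
Why: O-silylation of the hydrogen-bonded phenol with the reactive silyl triflate; this oxygen is the future O1' and stays masked until step 15.

**Step 6**
Reactants: 6 1,2-bis(benzyloxy)-4-ethynylbenzene; 8 4-(benzyloxy)-5-bromo-2-[(triisopropylsilyl)oxy]benzaldehyde
Product: 10 rac-1-{4-(benzyloxy)-5-bromo-2-[(triisopropylsilyl)oxy]phenyl}-3-[3,4-bis(benzyloxy)phenyl]prop-2-yn-1-ol, via alkynylmagnesium bromide 9 (not isolated)
Conditions: EtMgBr, THF, 0 °C → rt; then 8, −40 → 0 °C; aq. NH4Cl
Reagents that add atoms: none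
Why: Deprotonation of the terminal alkyne by the Grignard base and 1,2-addition of the alkynylmagnesium species to the aldehyde; the cold magnesium alkoxide is not expected to take the silyl group from the neighbouring phenol oxygen, and the carbinol centre may be racemic because step 7 removes it.

**Step 7**
Reactants: 10 rac-1-{4-(benzyloxy)-5-bromo-2-[(triisopropylsilyl)oxy]phenyl}-3-[3,4-bis(benzyloxy)phenyl]prop-2-yn-1-ol
Product: 11 1-(benzyloxy)-2-bromo-4-{3-[3,4-bis(benzyloxy)phenyl]prop-2-yn-1-yl}-5-[(triisopropylsilyl)oxy]benzene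
Conditions: Et3SiH, CF3CO2H, CH2Cl2, −40 → −10 °C
Reagents that add atoms: none
Why: Ionic hydrogenation of a benzylic, propargylic alcohol: the cation, stabilised by the ortho-silyloxy and para-benzyloxy groups of ring D, should take hydride from the silane at the benzylic carbon (future C4'), leaving the 1,3-diarylpropyne.

**Step 8**
Reactants: 11 1-(benzyloxy)-2-bromo-4-{3-[3,4-bis(benzyloxy)phenyl]prop-2-yn-1-yl}-5-[(triisopropylsilyl)oxy]benzene
Product: 12 1-(benzyloxy)-2-bromo-4-{(2Z)-3-[3,4-bis(benzyloxy)phenyl]prop-2-en-1-yl}-5-[(triisopropylsilyl)oxy]benzene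
Conditions: H2 (1 atm), Pd/CaCO3 poisoned with Pb(OAc)2, quinoline, EtOAc, rt
Reagents that add atoms: none
Why: Lindlar semihydrogenation: syn delivery of hydrogen to the alkyne on the poisoned surface gives the Z-olefin C2'=C3', and the aryl bromide and benzyl ethers are not cleaved by this catalyst.

**Step 9**
Reactants: 12 1-(benzyloxy)-2-bromo-4-{(2Z)-3-[3,4-bis(benzyloxy)phenyl]prop-2-en-1-yl}-5-[(triisopropylsilyl)oxy]benzene
Product: 13 2-{2-(benzyloxy)-5-[(2Z)-3-[3,4-bis(benzyloxy)phenyl]prop-2-en-1-yl]-4-[(triisopropylsilyl)oxy]phenyl}-4,4,5,5-tetramethyl-1,3,2-dioxaborolane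
Conditions: B2pin2, Pd(dppf)Cl2 (3 mol %), KOAc, 1,4-dioxane, 85 °C
Reagents that add atoms: bis(pinacolato)diboron, CC1(C)OB(OC1(C)C)B1OC(C)(C)C(C)(C)O1
Why: Miyaura borylation of the aryl bromide (oxidative addition, acetate-assisted transmetallation with the diboron, reductive elimination); the weak base leaves the silyl ether and the Z-olefin alone.

**Step 10**
Reactants: 4 (E)-3-{4-(benzyloxy)-2-[(triisopropylsilyl)oxy]phenyl}-1-[4-(benzyloxy)phenyl]prop-2-en-1-one; 13 ring D boronate
Product: 14 (3S)-3-{4-(benzyloxy)-2-[(triisopropylsilyl)oxy]phenyl}-3-{2-(benzyloxy)-5-[(2Z)-3-[3,4-bis(benzyloxy)phenyl]prop-2-en-1-yl]-4-[(triisopropylsilyl)oxy]phenyl}-1-[4-(benzyloxy)phenyl]propan-1-one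
Conditions: [RhCl(C2H4)2]2 (2.5 mol %), (R)-BINAP (5.5 mol %), K3PO4 (aq.), 1,4-dioxane/H2O 10:1, 60 °C
Reagents that add atoms: none
Why: Hayashi–Miyaura asymmetric 1,4-addition: ring D passes from boron to rhodium, the enone inserts into the aryl–rhodium bond and water frees the ketone; C4 is set by the ligand, since on the empirical model (S)-BINAP–rhodium aryls attack the α-si face of E-enones, so the (R)-ligand should deliver ring D to the α-re face and give the (3S)-ketone with the C4 configuration of the target.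

**Step 11**
Reactants: 14 (3S)-triaryl ketone
Product: 16 (1Z,3S)-1-[4-(benzyloxy)phenyl]-3,3-diarylprop-1-en-1-yl trifluoromethanesulfonate (aryl groups as in 14), via potassium Z-enolate 15 (not isolated)
Conditions: KN(SiMe3)2 (1.05 equiv), THF, −78 °C; PhNTf2, −78 → 0 °C
Reagents that add atoms: N-phenylbis(trifluoromethanesulfonimide), O=S(=O)(N(c1ccccc1)S(=O)(=O)C(F)(F)F)C(F)(F)F
Why: Kinetic deprotonation of the aryl ketone at C3 gives the Z-enolate (ring B and the C4 substituent avoid allylic strain) and O-sulfonylation keeps that geometry; C4–H is not acidified and stays configured.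

**Step 12**
Reactants: 16 (1Z,3S)-enol triflate
Product: 17 (S)-configured E,Z-diene: ring B–CH=CH–CH(ring A)(ring D) with E-olefin C2=C3, and the Z-olefin C2'=C3' on ring D; both phenols as triisopropylsilyl ethers
Conditions: Pd(OAc)2 (5 mol %), PPh3, Bu3N, HCO2H, DMF, 60 °C
Reagents that add atoms: none
Why: Palladium-catalysed formate reduction of the enol triflate: oxidative addition, exchange of triflate for formate, loss of CO2 and C–H reductive elimination with retention turn the Z-triflate into the E-olefin, with no benzylic cation that the ring A silyl ether could trap or that could scramble C4.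

**Step 13**
Reactants: 17 E,Z-diene
Product: 18 diene 17 with the Z-olefin converted into the (2'R,3'S)-cis-epoxide (C2' bears ring E); E-olefin intact
Conditions: (R,R)-N,N'-bis(3,5-di-tert-butylsalicylidene)-1,2-cyclohexanediaminomanganese chloride (5 mol %), 4-phenylpyridine N-oxide, NaOCl (aq., pH 11.3), CH2Cl2, 0 °C; Et3N-deactivated SiO2
Reagents that add atoms: sodium hypochlorite, [Na+].[O-]Cl
Why: Jacobsen–Katsuki epoxidation: the oxomanganese salen species transfers oxygen to the aryl-conjugated Z-olefin much faster than to the hindered E-olefin, and the (R,R)-catalyst, which gives (1R,2S)-epoxides from indene and cis-β-methylstyrene, should set C2' (R) and C3' (S).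

**Step 14**
Reactants: 18 mono-epoxide
Product: 19 bis-epoxide: (2S,3S)-trans-epoxide at C2–C3 (C2 bears ring B) and (2'R,3'S)-cis-epoxide, both phenols as triisopropylsilyl ethers
Conditions: 1,2:4,5-di-O-isopropylidene-β-L-erythro-2,3-hexodiulo-2,6-pyranose (0.3 equiv), Oxone (2KHSO5·KHSO4·K2SO4), K2CO3, Bu4NHSO4, MeCN/CH2(OMe)2, aq. Na2B4O7/Na2EDTA, 0 °C; Et3N-deactivated SiO2
Reagents that add atoms: potassium peroxymonosulfate (from Oxone), [K+].[O-]S(=O)(=O)OO
Why: Shi epoxidation: the chiral dioxirane formed from the ketone transfers oxygen to the E-olefin through a spiro transition state; the D-fructose ketone gives (R,R)-epoxides from trans-β-aryl olefins, so its L-enantiomer should set C2 (S) and C3 (S) under reagent control, while the basic buffer preserves the cis-epoxide and the silyl ethers.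

**Step 15**
Reactants: 19 bis-epoxide bis-silyl ether
Product: 20 bis-epoxide with free ring A and ring D phenols
Conditions: Bu4NF/AcOH (1:1, 2.5 equiv), THF, 0 °C; pH 7 buffer, used crude at once
Reagents that add atoms: none
Why: Fluoride cleavage of the two aryl silyl ethers; acetic acid keeps the freed oxygens as neutral phenols, so that no phenoxide opens an epoxide at C3 or C3' in the base-favoured 5-exo mode.

**Step 16**
Reactants: 20 bis-epoxide bis-phenol
Product: 21 penta-O-benzyl target, (2R,3S,4R)/(2'S,3'S), both 3-hydroxyls free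
Conditions: PPTS (0.2 equiv), CH2Cl2, −20 → 0 °C
Reagents that add atoms: none
Why: Pyridinium tosylate hydrogen-bonds to each epoxide oxygen and the neighbouring phenol attacks the benzylic carbon from the rear in a loose SN2 transition state; this is the acid-promoted intramolecular opening of an aryl epoxide by a phenol that is known as a single closure to flavan-3-ols, run here on two sites in one flask. Ring C closes 6-endo-tet by the ring A hydroxyl (O1) on C2 of the trans-epoxide, and ring F closes 6-endo-tet by the ring D hydroxyl (O1') on C2' of the cis-epoxide. C2 and C2' are the new stereocentres and each is set by inversion of its epoxide carbon, so the (2S,3S)-trans-epoxide gives the (2R,3S) 2,3-trans ring C and the (2'R,3'S)-cis-epoxide gives the (2'S,3'S) 2,3-cis ring F, while C3, C3' and C4 are not touched. The step needs 6-endo over 5-exo opening and inversion instead of ionisation: the first should follow from the 4-benzyloxyphenyl and 3,4-bis(benzyloxy)phenyl groups, which stabilise positive charge only at C2 and C2', and from the crowding of C3 by the diarylmethine; the second from a weak acid in a non-ionising solvent at low temperature with each nucleophile already held in reach. Site selectivity is built in, because O7' is a benzyl ether and each phenol reaches only its own epoxide through a six-membered transition state. The most exposed point is C2' of the cis-epoxide, where ionisation would lead to a 2,3-trans ring F.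

**Step 17**
Reactants: 21 penta-O-benzyl target
Product: 22 target, CNP0243811.4
Conditions: H2 (1 atm), Pd(OH)2/C, THF/MeOH, rt
Reagents that add atoms: none
Why: Hydrogenolysis of the five aryl benzyl ethers; under neutral conditions the benzylic ring bonds C2–O1 and C2'–O1' and all five stereocentres should be retained.

**Compound list**
1 | 4-(benzyloxy)-2-hydroxybenzaldehyde | O=Cc1ccc(OCc2ccccc2)cc1O | starting material
2 | 1-[4-(benzyloxy)phenyl]ethan-1-one | CC(=O)c1ccc(OCc2ccccc2)cc1 | starting material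
3 | (E)-3-[4-(benzyloxy)-2-hydroxyphenyl]-1-[4-(benzyloxy)phenyl]prop-2-en-1-one | O=C(/C=C/c1ccc(OCc2ccccc2)cc1O)c1ccc(OCc2ccccc2)cc1 | intermediate
4 | (E)-3-{4-(benzyloxy)-2-[(triisopropylsilyl)oxy]phenyl}-1-[4-(benzyloxy)phenyl]prop-2-en-1-one | O=C(/C=C/c1ccc(OCc2ccccc2)cc1O[Si](C(C)C)(C(C)C)C(C)C)c1ccc(OCc2ccccc2)cc1 | intermediate
5 | 3,4-bis(benzyloxy)benzaldehyde | O=Cc1ccc(OCc2ccccc2)c(OCc2ccccc2)c1 | starting material
6 | 1,2-bis(benzyloxy)-4-ethynylbenzene | C#Cc1ccc(OCc2ccccc2)c(OCc2ccccc2)c1 | intermediate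
7 | 4-(benzyloxy)-5-bromo-2-hydroxybenzaldehyde | O=Cc1cc(Br)c(OCc2ccccc2)cc1O | intermediate
8 | 4-(benzyloxy)-5-bromo-2-[(triisopropylsilyl)oxy]benzaldehyde | O=Cc1cc(Br)c(OCc2ccccc2)cc1O[Si](C(C)C)(C(C)C)C(C)C | intermediate
9 | {[3,4-bis(benzyloxy)phenyl]ethynyl}magnesium bromide | Br[Mg]C#Cc1ccc(OCc2ccccc2)c(OCc2ccccc2)c1 | intermediate (not isolated)
10 | rac-1-{4-(benzyloxy)-5-bromo-2-[(triisopropylsilyl)oxy]phenyl}-3-[3,4-bis(benzyloxy)phenyl]prop-2-yn-1-ol | OC(C#Cc1ccc(OCc2ccccc2)c(OCc2ccccc2)c1)c1cc(Br)c(OCc2ccccc2)cc1O[Si](C(C)C)(C(C)C)C(C)C | intermediate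
11 | 1-(benzyloxy)-2-bromo-4-{3-[3,4-bis(benzyloxy)phenyl]prop-2-yn-1-yl}-5-[(triisopropylsilyl)oxy]benzene | Brc1cc(CC#Cc2ccc(OCc3ccccc3)c(OCc3ccccc3)c2)c(O[Si](C(C)C)(C(C)C)C(C)C)cc1OCc1ccccc1 | intermediate
12 | 1-(benzyloxy)-2-bromo-4-{(2Z)-3-[3,4-bis(benzyloxy)phenyl]prop-2-en-1-yl}-5-[(triisopropylsilyl)oxy]benzene | Brc1cc(C/C=C\c2ccc(OCc3ccccc3)c(OCc3ccccc3)c2)c(O[Si](C(C)C)(C(C)C)C(C)C)cc1OCc1ccccc1 | intermediate
13 | 2-{2-(benzyloxy)-5-[(2Z)-3-[3,4-bis(benzyloxy)phenyl]prop-2-en-1-yl]-4-[(triisopropylsilyl)oxy]phenyl}-4,4,5,5-tetramethyl-1,3,2-dioxaborolane | CC1(C)OB(OC1(C)C)c1cc(C/C=C\c2ccc(OCc3ccccc3)c(OCc3ccccc3)c2)c(O[Si](C(C)C)(C(C)C)C(C)C)cc1OCc1ccccc1 | intermediate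
14 | (3S)-3-(ring A aryl)-3-(ring D aryl)-1-[4-(benzyloxy)phenyl]propan-1-one, silyl-protected | O=C(C[C@H](c1ccc(OCc2ccccc2)cc1O[Si](C(C)C)(C(C)C)C(C)C)c1cc(C/C=C\c2ccc(OCc3ccccc3)c(OCc3ccccc3)c2)c(O[Si](C(C)C)(C(C)C)C(C)C)cc1OCc1ccccc1)c1ccc(OCc2ccccc2)cc1 | intermediate
15 | potassium (Z)-enolate of 14 | [K+].[O-]/C(=C\[C@H](c1ccc(OCc2ccccc2)cc1O[Si](C(C)C)(C(C)C)C(C)C)c1cc(C/C=C\c2ccc(OCc3ccccc3)c(OCc3ccccc3)c2)c(O[Si](C(C)C)(C(C)C)C(C)C)cc1OCc1ccccc1)c1ccc(OCc2ccccc2)cc1 | intermediate (not isolated)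
16 | (1Z,3S)-enol triflate of 14 | FC(F)(F)S(=O)(=O)O/C(=C\[C@H](c1ccc(OCc2ccccc2)cc1O[Si](C(C)C)(C(C)C)C(C)C)c1cc(C/C=C\c2ccc(OCc3ccccc3)c(OCc3ccccc3)c2)c(O[Si](C(C)C)(C(C)C)C(C)C)cc1OCc1ccccc1)c1ccc(OCc2ccccc2)cc1 | intermediate
17 | (S)-E,Z-diene (E-olefin C2=C3, Z-olefin C2'=C3'), bis-silyl ether | c1ccccc1COc1ccc(/C=C/[C@H](c2ccc(OCc3ccccc3)cc2O[Si](C(C)C)(C(C)C)C(C)C)c2cc(C/C=C\c3ccc(OCc4ccccc4)c(OCc4ccccc4)c3)c(O[Si](C(C)C)(C(C)C)C(C)C)cc2OCc2ccccc2)cc1 | intermediate
18 | (2'R,3'S)-cis-epoxide with E-olefin, bis-silyl ether | c1ccccc1COc1ccc(/C=C/[C@H](c2ccc(OCc3ccccc3)cc2O[Si](C(C)C)(C(C)C)C(C)C)c2cc(C[C@@H]3O[C@@H]3c3ccc(OCc4ccccc4)c(OCc4ccccc4)c3)c(O[Si](C(C)C)(C(C)C)C(C)C)cc2OCc2ccccc2)cc1 | intermediate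
19 | (2S,3S)-trans-/(2'R,3'S)-cis-bis-epoxide, bis-silyl ether | c1ccccc1COc1ccc(cc1)[C@@H]1O[C@H]1[C@H](c1ccc(OCc2ccccc2)cc1O[Si](C(C)C)(C(C)C)C(C)C)c1cc(C[C@@H]2O[C@@H]2c2ccc(OCc3ccccc3)c(OCc3ccccc3)c2)c(O[Si](C(C)C)(C(C)C)C(C)C)cc1OCc1ccccc1 | intermediate
20 | bis-epoxide with free ring A and ring D phenols | c1ccccc1COc1ccc(cc1)[C@@H]1O[C@H]1[C@H](c1ccc(OCc2ccccc2)cc1O)c1cc(C[C@@H]2O[C@@H]2c2ccc(OCc3ccccc3)c(OCc3ccccc3)c2)c(O)cc1OCc1ccccc1 | intermediate
21 | penta-O-benzyl target | c1ccccc1COc1ccc([C@H]2Oc3cc(OCc4ccccc4)ccc3[C@H](c3cc4c(cc3OCc3ccccc3)O[C@@H](c3ccc(OCc5ccccc5)c(OCc5ccccc5)c3)[C@@H](O)C4)[C@@H]2O)cc1 | intermediate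
22 | CNP0243811.4 | Oc1ccc([C@H]2Oc3cc(O)ccc3[C@H](c3cc4c(cc3O)O[C@@H](c3ccc(O)c(O)c3)[C@@H](O)C4)[C@@H]2O)cc1 | target

**Step count**
Total: 17 steps. Longest linear sequence: 14 steps (1 → 7 → 8 → 10 → 11 → 12 → 13 → 14 → 16 → 17 → 18 → 19 → 20 → 21 → 22).

**Steps most likely to fail**

Step 16. The two closures may not tolerate one acidity. The cis-epoxide may ionise at C2' before the ring D phenol arrives, with loss of inversion or a hydride shift to a benzyl ketone, or one ring may lag while the other product sits in acid. The fallback runs the two closures as separate single closures. It sets out from 18. Buffered Bu4NF/AcOH should free both phenols to give the bis-phenol cis-epoxide F1. PPTS in CH2Cl2 then closes ring F alone to the 2,3-cis-chromanol F2, since only the ring D phenol has an epoxide within reach. TIPSCl and imidazole re-silylate the ring A phenol selectively over the secondary 3'-hydroxyl to give the silyl ether F3. Shi epoxidation with the L-fructose-derived ketone gives the (2S,3S)-trans-epoxide F4. Bu4NF/AcOH frees the epoxy phenol F5, and PPTS closes ring C. The fallback comes back to the route at 21.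

Step 13. Bond rotation in the stepwise oxygen transfer may leak to the trans-epoxide, facial discrimination on this acyclic electron-rich Z-olefin may be incomplete, and the oxidant may also attack the E-olefin. The fallback replaces the metal-oxo transfer by a concerted one from a chiral dioxirane: the glucose-derived spiro-oxazolidinone ketone of the Shi epoxidation family for cis-olefins, in the enantiomer that gives the (1R,2S)-epoxide from cis-β-methylstyrene, with Oxone in buffered MeCN/CH2(OMe)2 at low conversion of oxidant. Dioxiranes react faster with cis- than with trans-olefins and cannot isomerise the olefin. The fallback sets out from 17 and comes back at 18; no new compound arises (F0).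

Step 10. Insertion at the β-carbon next to the ortho-silyloxy group may be slow enough for protodeboronation of the electron-rich boronate to win, or the facial preference may be weak. The fallback is an auxiliary-controlled cuprate addition and sets out from 1 and 12. Aldehyde 1 is silylated (TIPSOTf, 2,6-lutidine) to 4-(benzyloxy)-2-[(triisopropylsilyl)oxy]benzaldehyde F6. Horner–Wadsworth–Emmons reaction with diethyl {2-oxo-2-[(4R)-2-oxo-4-phenyl-1,3-oxazolidin-3-yl]ethyl}phosphonate (LiCl, iPr2NEt, MeCN) gives the (E)-enoyl oxazolidinone F7. Bromide 12 with Mg in THF gives the arylmagnesium bromide F8. F8 with CuBr·SMe2 adds to F7 at −40 °C anti to the 4-phenyl group of the magnesium-chelated syn-s-cis conformer, which should give the (3S)-adduct F9. MeNH(OMe)·HCl and AlMe3 convert F9 into the Weinreb amide F10, and 4-BnOC6H4MgBr gives the ketone. The fallback comes back to the route at 14.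

**Further compounds**
F1 | step 16 | bis-phenol (2'R,3'S)-cis-epoxide with E-olefin | c1ccccc1COc1ccc(/C=C/[C@H](c2ccc(OCc3ccccc3)cc2O)c2cc(C[C@@H]3O[C@@H]3c3ccc(OCc4ccccc4)c(OCc4ccccc4)c3)c(O)cc2OCc2ccccc2)cc1
F2 | step 16 | ring F closed (2'S,3'S)-chromanol with free ring A phenol and E-olefin | c1ccccc1COc1ccc(/C=C/[C@H](c2ccc(OCc3ccccc3)cc2O)c2cc3c(cc2OCc2ccccc2)O[C@@H](c2ccc(OCc4ccccc4)c(OCc4ccccc4)c2)[C@@H](O)C3)cc1
F3 | step 16 | ring A O-triisopropylsilyl ether of F2 | c1ccccc1COc1ccc(/C=C/[C@H](c2ccc(OCc3ccccc3)cc2O[Si](C(C)C)(C(C)C)C(C)C)c2cc3c(cc2OCc2ccccc2)O[C@@H](c2ccc(OCc4ccccc4)c(OCc4ccccc4)c2)[C@@H](O)C3)cc1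
F4 | step 16 | (2S,3S)-trans-epoxide of F3 | c1ccccc1COc1ccc(cc1)[C@@H]1O[C@H]1[C@H](c1ccc(OCc2ccccc2)cc1O[Si](C(C)C)(C(C)C)C(C)C)c1cc2c(cc1OCc1ccccc1)O[C@@H](c1ccc(OCc3ccccc3)c(OCc3ccccc3)c1)[C@@H](O)C2
F5 | step 16 | (2S,3S)-trans-epoxide with free ring A phenol, ring F closed | c1ccccc1COc1ccc(cc1)[C@@H]1O[C@H]1[C@H](c1ccc(OCc2ccccc2)cc1O)c1cc2c(cc1OCc1ccccc1)O[C@@H](c1ccc(OCc3ccccc3)c(OCc3ccccc3)c1)[C@@H](O)C2
F0 | step 13 | none | none
F6 | step 10 | 4-(benzyloxy)-2-[(triisopropylsilyl)oxy]benzaldehyde | O=Cc1ccc(OCc2ccccc2)cc1O[Si](C(C)C)(C(C)C)C(C)C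
F7 | step 10 | (4R)-3-[(2E)-3-{4-(benzyloxy)-2-[(triisopropylsilyl)oxy]phenyl}prop-2-enoyl]-4-phenyl-1,3-oxazolidin-2-one | O=C(/C=C/c1ccc(OCc2ccccc2)cc1O[Si](C(C)C)(C(C)C)C(C)C)N1C(=O)OC[C@H]1c1ccccc1
F8 | step 10 | arylmagnesium bromide from 12 | Br[Mg]c1cc(C/C=C\c2ccc(OCc3ccccc3)c(OCc3ccccc3)c2)c(O[Si](C(C)C)(C(C)C)C(C)C)cc1OCc1ccccc1
F9 | step 10 | (4R)-3-[(3S)-3-(ring A aryl)-3-(ring D aryl)propanoyl]-4-phenyl-1,3-oxazolidin-2-one | O=C(C[C@H](c1ccc(OCc2ccccc2)cc1O[Si](C(C)C)(C(C)C)C(C)C)c1cc(C/C=C\c2ccc(OCc3ccccc3)c(OCc3ccccc3)c2)c(O[Si](C(C)C)(C(C)C)C(C)C)cc1OCc1ccccc1)N1C(=O)OC[C@H]1c1ccccc1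
F10 | step 10 | (3S)-N-methoxy-N-methyl-3-(ring A aryl)-3-(ring D aryl)propanamide | CON(C)C(=O)C[C@H](c1ccc(OCc2ccccc2)cc1O[Si](C(C)C)(C(C)C)C(C)C)c1cc(C/C=C\c2ccc(OCc3ccccc3)c(OCc3ccccc3)c2)c(O[Si](C(C)C)(C(C)C)C(C)C)cc1OCc1ccccc1
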